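**Strategy.** The target is cut at C4–C5 and at the C3–O bond of a temporary oxirane. Quaternary carbinol C3 hangs on ring methine C1' of the cyclohexane, whose C2' and C6' arms differ only at the remote C3'/C4' halides, so the ring cannot bias C3. The key step therefore lets a tartrate–titanium reagent epoxidise the exocyclic C3=C4 alkene, with the C2 carbinol as the directing allylic alcohol. This fixes C3 and arms C4 for the isobutenyl nucleophile in one operation. Its precursor is (2S)-3-(3-bromo-4-chloro-4-methylcyclohexyl)but-3-en-2-ol, whose ring stereocentres come from a catalytic bromochlorination and an auxiliary-controlled ring closure.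

Key step: step 12

Labels: chain C1 (acetyl CH3), C2, C3 (carbinol), C4, C5, C6 (CMe2); ring C1'–C6', with C1' on C3, Br on C3', Cl and CH3 on C4'.

Remark on the chemistry: the epoxidation substrate is carried as the (2S)-carbinol and paired with L-(+)-diisopropyl tartrate, because the fast-reacting (S)-carbinol of this antipode receives oxygen on the C3 face that the target needs (erythro oxirane, carbinol S, oxirane carbon R); the (2R)-carbinol with the D-(−)-tartrate would give the C3 epimer.

Assumption: in step 4 the ligand antipode is the one that gives the (5S,6S) bromochloride; the remote auxiliary is taken to have no influence on this.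

Step 1
Reactants: 1 but-2-yn-1-ol
Product: 3 (Z)-3-iodobut-2-en-1-ol, via cyclic sodium alkenylalanate 2 (not isolated)
Conditions: NaAlH2(OCH2CH2OMe)2, THF, 0 °C to rt; then I2, THF, −78 to 0 °C
Reagents that add atoms: iodine, II
Why: Hydroxyl-directed trans-hydroalumination puts aluminium on C3 cis to the CH2O group (a five-membered alanate), and iodinolysis with retention should give the Z vinyl iodide (hydroalumination–iodination of a propargylic alcohol).

Step 2
Reactants: 4 (R)-4-benzyloxazolidin-2-one; 5 but-3-enoyl chloride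
Product: 7 (R)-4-benzyl-3-(but-3-enoyl)oxazolidin-2-one, via lithium oxazolidinide 6 (not isolated)
Conditions: n-BuLi, THF, −78 °C; then 5, −78 °C
Reagents that add atoms: none
Why: N-Acylation of the lithiated oxazolidinone by the acid chloride at −78 °C should give the imide before base can move the terminal alkene into conjugation.

Step 3
Reactants: 7 (R)-4-benzyl-3-(but-3-enoyl)oxazolidin-2-one; 3 (Z)-3-iodobut-2-en-1-ol
Product: 9 (R)-4-benzyl-3-[(Z)-7-hydroxy-5-methylhept-5-enoyl]oxazolidin-2-one, via B-alkyl-9-BBN adduct 8 (not isolated)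
Conditions: 9-BBN, THF, 0 °C to rt; then 3, PdCl2(dppf) (5 mol%), AsPh3, Cs2CO3, DMF–H2O, rt
Reagents that add atoms: none
Why: Anti-Markovnikov hydroboration of the terminal alkene and B-alkyl Suzuki–Miyaura coupling with the vinyl iodide, which keeps the alkene geometry, should give the Z trisubstituted allylic alcohol with CH2OH and the chain cis.

Step 4
Reactants: 9 (R)-4-benzyl-3-[(Z)-7-hydroxy-5-methylhept-5-enoyl]oxazolidin-2-one
Product: 10 (R)-4-benzyl-3-[(5S,6S)-6-bromo-5-chloro-7-hydroxy-5-methylheptanoyl]oxazolidin-2-one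
Conditions: NBS, ClTi(OiPr)3 (1.1 equiv), chiral tridentate O,N,O Schiff-base ligand (0.2 equiv), hexanes–CH2Cl2, −20 °C
Reagents that add atoms: N-bromosuccinimide, O=C1CCC(=O)N1Br; chlorotitanium triisopropoxide, CC(C)O[Ti](Cl)(OC(C)C)OC(C)C
Why: Titanium-mediated catalytic enantioselective bromochlorination of an allylic alcohol: the titanium-bound alkoxide and the chiral ligand direct bromonium formation to one alkene face and chloride opens it anti at the tertiary carbon, so anti addition across the Z alkene should set C6 (Br) and C5 (Cl) as S,S, the future C3' and C4'.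

Step 5
Reactants: 10 (R)-4-benzyl-3-[(5S,6S)-6-bromo-5-chloro-7-hydroxy-5-methylheptanoyl]oxazolidin-2-one
Product: 11 (R)-4-benzyl-3-[(5S,6S)-6-bromo-5-chloro-5-methyl-7-(trifluoromethanesulfonyloxy)heptanoyl]oxazolidin-2-one
Conditions: Tf2O, 2,6-lutidine, CH2Cl2, −78 °C
Reagents that add atoms: trifluoromethanesulfonic anhydride, O=S(=O)(OS(=O)(=O)C(F)(F)F)C(F)(F)F
Why: Sulfonylation of the primary alcohol with Tf2O and a hindered pyridine base at −78 °C should give the primary triflate, which is taken on at once after a cold aqueous wash.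

Step 6
Reactants: 11 (R)-4-benzyl-3-[(5S,6S)-6-bromo-5-chloro-5-methyl-7-(trifluoromethanesulfonyloxy)heptanoyl]oxazolidin-2-one
Product: 13 (R)-4-benzyl-3-[(1S,3S,4S)-3-bromo-4-chloro-4-methylcyclohexane-1-carbonyl]oxazolidin-2-one, via sodium Z-enolate 12 (not isolated)
Conditions: NaN(SiMe3)2 (1.05 equiv), THF, −78 to −40 °C
Reagents that add atoms: none
Why: Intramolecular Evans alkylation (6-exo-tet ring closure): the chelated Z-enolate alkylates at C1' with the tethered primary triflate carbon C2' on the face away from the benzyl group, which with the (R)-auxiliary should set C1' as S, the triflate being displaced far faster than the hindered secondary bromide or the tertiary chloride.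

Step 7
Reactants: 13 (R)-4-benzyl-3-[(1S,3S,4S)-3-bromo-4-chloro-4-methylcyclohexane-1-carbonyl]oxazolidin-2-one
Product: 14 S-ethyl (1S,3S,4S)-3-bromo-4-chloro-4-methylcyclohexane-1-carbothioate
Conditions: EtSH, n-BuLi, THF, 0 °C
Reagents that add atoms: ethanethiol, CCS
Why: Thiolate attacks the exocyclic imide carbonyl (auxiliary cleavage by transthioesterification) and, being weakly basic, should leave the C1' stereocentre and both halides untouched while the auxiliary is recovered.

Step 8
Reactants: 14 S-ethyl (1S,3S,4S)-3-bromo-4-chloro-4-methylcyclohexane-1-carbothioate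
Product: 15 1-[(1S,3S,4S)-3-bromo-4-chloro-4-methylcyclohexyl]ethan-1-one
Conditions: Me2CuLi (from MeLi and CuI), Et2O, −78 °C
Reagents that add atoms: lithium dimethylcuprate, [Li+].C[Cu-]C
Why: Acyl substitution of the thioester by lithium dimethylcuprate stops at the methyl ketone, and at −78 °C the cuprate should not react with the hindered secondary bromide.

Step 9
Reactants: 15 1-[(1S,3S,4S)-3-bromo-4-chloro-4-methylcyclohexyl]ethan-1-one
Product: 17 1-[(1S,3S,4S)-3-bromo-4-chloro-4-methylcyclohexyl]ethenyl trifluoromethanesulfonate, via potassium enolate 16 (not isolated)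
Conditions: KN(SiMe3)2, THF, −78 °C; then PhNTf2, −78 to 0 °C
Reagents that add atoms: N-phenylbis(trifluoromethanesulfonimide), O=S(=O)(N(c1ccccc1)S(=O)(=O)C(F)(F)F)C(F)(F)F
Why: Kinetic deprotonation on the methyl side and O-triflation of the enolate (enol triflate formation) should give the terminal vinyl triflate and avoid the C1' enolate, which could epimerise or displace the ring bromide.

Step 10
Reactants: 17 1-[(1S,3S,4S)-3-bromo-4-chloro-4-methylcyclohexyl]ethenyl trifluoromethanesulfonate; 18 tributyl(1-ethoxyvinyl)stannane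
Product: 20 3-[(1S,3S,4S)-3-bromo-4-chloro-4-methylcyclohexyl]but-3-en-2-one, via 2-ethoxydiene 19 (not isolated)
Conditions: Pd(PPh3)4 (5 mol%), LiCl, THF, 60 °C; then 1 M HCl, rt
Reagents that add atoms: water, O
Why: Stille coupling of the vinyl triflate with the 1-ethoxyvinyl stannane (an acetyl anion equivalent) and acid hydrolysis of the enol ether should give the α-methylene ketone, zerovalent palladium with PPh3 being too slow in oxidative addition to unactivated alkyl halides to disturb the ring.

Step 11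
Reactants: 20 3-[(1S,3S,4S)-3-bromo-4-chloro-4-methylcyclohexyl]but-3-en-2-one
Product: 21 (2S)-3-[(1S,3S,4S)-3-bromo-4-chloro-4-methylcyclohexyl]but-3-en-2-ol
Conditions: (R)-2-methyl-CBS-oxazaborolidine (0.2 equiv), catecholborane, toluene, −78 °C
Reagents that add atoms: none
Why: Corey–Bakshi–Shibata reduction: the (R)-oxazaborolidine binds the ketone with the branched alkenyl group as the large substituent and should deliver hydride to give the (S)-carbinol at C2, catecholborane at −78 °C sparing the 1,1-disubstituted alkene.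

Step 12
Reactants: 21 (2S)-3-[(1S,3S,4S)-3-bromo-4-chloro-4-methylcyclohexyl]but-3-en-2-ol
Product: 22 (1S)-1-{(2R)-2-[(1S,3S,4S)-3-bromo-4-chloro-4-methylcyclohexyl]oxiran-2-yl}ethan-1-ol
Conditions: Ti(OiPr)4 (0.2 equiv), L-(+)-diisopropyl tartrate (0.25 equiv), t-BuOOH (1.5 equiv), 4 Å molecular sieves, CH2Cl2, −20 °C
Reagents that add atoms: tert-butyl hydroperoxide, CC(C)(C)OO
Why: Ligand exchange on the titanium tartrate dimer (tetravalent titanium) places the C2 alkoxide and the tert-butyl peroxide on one metal centre, from which the distal peroxide oxygen is handed to the C3=C4 π bond so that C3–O and C4–O form in a single concerted event. The closest known reaction is the Sharpless asymmetric epoxidation of secondary, 2-substituted allylic alcohols as used for kinetic resolution, here run on a single matched epimer. The oxirane (C3–O–C4) closes by direct oxygen-atom transfer, a [2+1] addition to the alkene, and not by a separate substitution. The new stereocentre C3 is set by the tartrate antipode: L-(+)-tartrate puts oxygen on the face that makes the oxirane carbon R, and the (S)-carbinol is the fast-reacting partner of this antipode, so the erythro product is expected. The step needs face selectivity at a 1,1-disubstituted alkene that the nearly symmetric ring cannot bias, which the matched C2 carbinol from step 11 secures, and chemoselectivity for the allylic alkene, which holds because nothing present is basic or nucleophilic enough to touch the ring C–Br and C–Cl bonds. Catalytic titanium with molecular sieves at −20 °C should limit Lewis-acid opening of the 2,2-disubstituted oxirane.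

Step 13
Reactants: 22 (1S)-1-{(2R)-2-[(1S,3S,4S)-3-bromo-4-chloro-4-methylcyclohexyl]oxiran-2-yl}ethan-1-ol; 23 (2-methylprop-1-en-1-yl)magnesium bromide
Product: 24 (2S,3S)-3-[(1S,3S,4S)-3-bromo-4-chloro-4-methylcyclohexyl]-6-methylhept-5-ene-2,3-diol
Conditions: 23 (3.5 equiv), CuI (0.2 equiv), THF, −40 to 0 °C
Reagents that add atoms: none
Why: Copper-catalysed Grignard opening (SN2) of the 2,2-disubstituted oxirane at its unhindered CH2 carbon C4 should form the C4–C5 bond and release the tertiary C3 hydroxyl without touching the C3 configuration, one extra equivalent of the Grignard reagent being spent on the C2 hydroxyl.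

Step 14
Reactants: 24 (2S,3S)-3-[(1S,3S,4S)-3-bromo-4-chloro-4-methylcyclohexyl]-6-methylhept-5-ene-2,3-diol
Product: 25 (3S)-3-[(1S,3S,4S)-3-bromo-4-chloro-4-methylcyclohexyl]-3-hydroxy-6-methylhept-5-en-2-one
Conditions: SO3·pyridine, DMSO, iPr2NEt, CH2Cl2, 0 °C
Reagents that add atoms: none
Why: Parikh–Doering oxidation should convert the secondary C2 carbinol into the ketone without glycol cleavage, the tertiary C3 hydroxyl being inert, and it removes the hydroxyl that could later open the C5–C6 oxirane by 5-exo attack.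

Step 15
Reactants: 25 (3S)-3-[(1S,3S,4S)-3-bromo-4-chloro-4-methylcyclohexyl]-3-hydroxy-6-methylhept-5-en-2-one
Product: 26 (3S)-3-[(1S,3S,4S)-3-bromo-4-chloro-4-methylcyclohexyl]-4-[(2R)-3,3-dimethyloxiran-2-yl]-3-hydroxybutan-2-one
Conditions: D-fructose-derived Shi ketone (0.3 equiv), 2KHSO5·KHSO4·K2SO4, K2CO3, Bu4NHSO4, Na2B4O7/Na2EDTA buffer, MeCN–CH2(OMe)2–H2O, 0 °C
Reagents that add atoms: potassium peroxymonosulfate, [K+].[O-]S(=O)(=O)OO
Why: Shi asymmetric epoxidation: the dioxirane formed from the D-fructose-derived ketone transfers oxygen to the trisubstituted C5=C6 alkene through a spiro transition state, which should set C5 as R under reagent control at a buffered pH that the tertiary ketol and the ring halides tolerate.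

**Compound list**

1 | but-2-yn-1-ol | CC#CCO | starting material
2 | sodium salt of the five-membered alkenylalanate from 1 (Al on C3, cis to CH2O, two 2-methoxyethoxy groups on Al) | [Na+].CC1=CCO[Al-]1(OCCOC)OCCOC | intermediate
3 | (Z)-3-iodobut-2-en-1-ol | C/C(I)=C/CO | intermediate
4 | (R)-4-benzyloxazolidin-2-one | O=C1N[C@H](Cc2ccccc2)CO1 | starting material
5 | but-3-enoyl chloride | C=CCC(=O)Cl | starting material
6 | lithium (R)-4-benzyl-2-oxooxazolidin-3-ide | [Li+].O=C1[N-][C@H](Cc2ccccc2)CO1 | intermediate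
7 | (R)-4-benzyl-3-(but-3-enoyl)oxazolidin-2-one | C=CCC(=O)N1[C@H](Cc2ccccc2)COC1=O | intermediate
8 | (R)-4-benzyl-3-[4-(9-borabicyclo[3.3.1]nonan-9-yl)butanoyl]oxazolidin-2-one | O=C(CCCB1C2CCCC1CCC2)N1[C@H](Cc2ccccc2)COC1=O | intermediate
9 | (R)-4-benzyl-3-[(Z)-7-hydroxy-5-methylhept-5-enoyl]oxazolidin-2-one | O=C(CCC/C(C)=C\CO)N1[C@H](Cc2ccccc2)COC1=O | intermediate
10 | (R)-4-benzyl-3-[(5S,6S)-6-bromo-5-chloro-7-hydroxy-5-methylheptanoyl]oxazolidin-2-one | O=C(CCC[C@](C)(Cl)[C@@H](Br)CO)N1[C@H](Cc2ccccc2)COC1=O | intermediate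
11 | (R)-4-benzyl-3-[(5S,6S)-6-bromo-5-chloro-5-methyl-7-(trifluoromethanesulfonyloxy)heptanoyl]oxazolidin-2-one | O=C(CCC[C@](C)(Cl)[C@@H](Br)COS(=O)(=O)C(F)(F)F)N1[C@H](Cc2ccccc2)COC1=O | intermediate
12 | sodium Z-enolate of 11 | [Na+].[O-]/C(=C\CC[C@](C)(Cl)[C@@H](Br)COS(=O)(=O)C(F)(F)F)N1[C@H](Cc2ccccc2)COC1=O | intermediate
13 | (R)-4-benzyl-3-[(1S,3S,4S)-3-bromo-4-chloro-4-methylcyclohexane-1-carbonyl]oxazolidin-2-one | O=C([C@H]1CC[C@](C)(Cl)[C@@H](Br)C1)N1[C@H](Cc2ccccc2)COC1=O | intermediate
14 | S-ethyl (1S,3S,4S)-3-bromo-4-chloro-4-methylcyclohexane-1-carbothioate | CCSC(=O)[C@H]1CC[C@](C)(Cl)[C@@H](Br)C1 | intermediate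
15 | 1-[(1S,3S,4S)-3-bromo-4-chloro-4-methylcyclohexyl]ethan-1-one | CC(=O)[C@H]1CC[C@](C)(Cl)[C@@H](Br)C1 | intermediate
16 | potassium 1-[(1S,3S,4S)-3-bromo-4-chloro-4-methylcyclohexyl]ethen-1-olate | [K+].[O-]C(=C)[C@H]1CC[C@](C)(Cl)[C@@H](Br)C1 | intermediate
17 | 1-[(1S,3S,4S)-3-bromo-4-chloro-4-methylcyclohexyl]ethenyl trifluoromethanesulfonate | C=C(OS(=O)(=O)C(F)(F)F)[C@H]1CC[C@](C)(Cl)[C@@H](Br)C1 | intermediate
18 | tributyl(1-ethoxyvinyl)stannane | CCCC[Sn](CCCC)(CCCC)C(=C)OCC | starting material
19 | 2-ethoxy-3-[(1S,3S,4S)-3-bromo-4-chloro-4-methylcyclohexyl]buta-1,3-diene | C=C(OCC)C(=C)[C@H]1CC[C@](C)(Cl)[C@@H](Br)C1 | intermediate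
20 | 3-[(1S,3S,4S)-3-bromo-4-chloro-4-methylcyclohexyl]but-3-en-2-one | CC(=O)C(=C)[C@H]1CC[C@](C)(Cl)[C@@H](Br)C1 | intermediate
21 | (2S)-3-[(1S,3S,4S)-3-bromo-4-chloro-4-methylcyclohexyl]but-3-en-2-ol | C[C@H](O)C(=C)[C@H]1CC[C@](C)(Cl)[C@@H](Br)C1 | intermediate
22 | (1S)-1-{(2R)-2-[(1S,3S,4S)-3-bromo-4-chloro-4-methylcyclohexyl]oxiran-2-yl}ethan-1-ol | C[C@H](O)[C@]2(CO2)[C@H]1CC[C@](C)(Cl)[C@@H](Br)C1 | intermediate
23 | (2-methylprop-1-en-1-yl)magnesium bromide | CC(C)=C[Mg]Br | starting material
24 | (2S,3S)-3-[(1S,3S,4S)-3-bromo-4-chloro-4-methylcyclohexyl]-6-methylhept-5-ene-2,3-diol | C[C@H](O)[C@](O)(CC=C(C)C)[C@H]1CC[C@](C)(Cl)[C@@H](Br)C1 | intermediate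
25 | (3S)-3-[(1S,3S,4S)-3-bromo-4-chloro-4-methylcyclohexyl]-3-hydroxy-6-methylhept-5-en-2-one | CC(=O)[C@](O)(CC=C(C)C)[C@H]1CC[C@](C)(Cl)[C@@H](Br)C1 | intermediate
26 | (3S)-3-[(1S,3S,4S)-3-bromo-4-chloro-4-methylcyclohexyl]-4-[(2R)-3,3-dimethyloxiran-2-yl]-3-hydroxybutan-2-one | CC(=O)[C@](O)(C[C@H]1OC1(C)C)[C@H]1CC[C@](C)(Cl)[C@@H](Br)C1 | target

Total step count: 15. Longest linear sequence: 14 steps (from 4, steps 2 to 15).

**Steps most likely to fail**

Step 6 (ring closure). What may go wrong: elimination or bromine-assisted ionisation of the β-bromo triflate may outrun the 6-exo closure, or the enolate may close slowly on the face that the auxiliary demands and then decompose. The fallback sets out from 3 and comes back at 15; it exchanges the auxiliary for a small, strongly nucleophilic nitrile anion and sorts C1' by separation. Negishi coupling of 3 with commercial 3-cyanopropylzinc bromide (Pd(PPh3)4, THF, rt) should give (Z)-7-hydroxy-5-methylhept-5-enenitrile F1. Bromochlorination under the conditions of step 4 should give (5S,6S)-6-bromo-5-chloro-7-hydroxy-5-methylheptanenitrile F2, and Tf2O with 2,6-lutidine should give (5S,6S)-6-bromo-5-chloro-5-methyl-7-(trifluoromethanesulfonyloxy)heptanenitrile F3. LiN(iPr)2 in THF at −78 °C forms the α-lithio nitrile F4, which should close by intramolecular nitrile-anion alkylation to (1S,3S,4S)-3-bromo-4-chloro-4-methylcyclohexane-1-carbonitrile F5 together with its C1 epimer (1R,3S,4S)-3-bromo-4-chloro-4-methylcyclohexane-1-carbonitrile F6, to be separated by chromatography. Addition of MeMgBr to F5 gives the N-bromomagnesio ketimine F7, and aqueous HCl hydrolyses it to 15.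

Step 4 (bromochlorination). What may go wrong: the imide may compete with the allylic alkoxide for titanium, so that enantiofacial control is lost or the reaction stalls. The fallback sets out from 3 and comes back at 10; it carries the carboxyl as a tert-butyl ester through the halogenation and attaches the auxiliary afterwards. 9-BBN hydroboration of commercial tert-butyl but-3-enoate gives tert-butyl 4-(9-borabicyclo[3.3.1]nonan-9-yl)butanoate F8, and Suzuki–Miyaura coupling with 3 (as in step 3) should give tert-butyl (Z)-7-hydroxy-5-methylhept-5-enoate F9. Bromochlorination as in step 4 should give tert-butyl (5S,6S)-6-bromo-5-chloro-7-hydroxy-5-methylheptanoate F10. Silylation (t-BuPh2SiCl, imidazole) gives tert-butyl (5S,6S)-6-bromo-7-[tert-butyl(diphenyl)silyl]oxy-5-chloro-5-methylheptanoate F11, and CF3CO2H in CH2Cl2 at 0 °C frees (5S,6S)-6-bromo-7-[tert-butyl(diphenyl)silyl]oxy-5-chloro-5-methylheptanoic acid F12. Pivaloyl chloride and Et3N form the mixed pivalic anhydride F13, which acylates 6 to give (R)-4-benzyl-3-{(5S,6S)-6-bromo-7-[tert-butyl(diphenyl)silyl]oxy-5-chloro-5-methylheptanoyl}oxazolidin-2-one F14. HF·pyridine then returns 10.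

Step 12 (key epoxidation). What may go wrong: poor facial selectivity at the hindered 1,1-disubstituted alkene, or titanium-promoted opening of the 2,2-disubstituted oxirane. The fallback sets out from 21 and comes back at 22; it moves the stereocontrol from the tartrate to the substrate. Hydroxyl-directed epoxidation with VO(acac)2 (2 mol%) and t-BuOOH in CH2Cl2 at 0 °C uses no chiral ligand. Allylic 1,2-strain between the C2 methyl and the ring on C3 should steer oxygen to the erythro face, so the (S)-carbinol set in step 11 should give the same epoxy alcohol 22.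

**Further compounds**

F1 | step 6 | (Z)-7-hydroxy-5-methylhept-5-enenitrile | N#CCCC/C(C)=C\CO
F2 | step 6 | (5S,6S)-6-bromo-5-chloro-7-hydroxy-5-methylheptanenitrile | N#CCCC[C@](C)(Cl)[C@@H](Br)CO
F3 | step 6 | (5S,6S)-6-bromo-5-chloro-5-methyl-7-(trifluoromethanesulfonyloxy)heptanenitrile | N#CCCC[C@](C)(Cl)[C@@H](Br)COS(=O)(=O)C(F)(F)F
F4 | step 6 | α-lithio nitrile of F3 | [Li+].N#C[CH-]CC[C@](C)(Cl)[C@@H](Br)COS(=O)(=O)C(F)(F)F
F5 | step 6 | (1S,3S,4S)-3-bromo-4-chloro-4-methylcyclohexane-1-carbonitrile | N#C[C@H]1CC[C@](C)(Cl)[C@@H](Br)C1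
F6 | step 6 | (1R,3S,4S)-3-bromo-4-chloro-4-methylcyclohexane-1-carbonitrile | N#C[C@@H]1CC[C@](C)(Cl)[C@@H](Br)C1
F7 | step 6 | N-bromomagnesio ketimine of 15 | CC(=N[Mg]Br)[C@H]1CC[C@](C)(Cl)[C@@H](Br)C1
F8 | step 4 | tert-butyl 4-(9-borabicyclo[3.3.1]nonan-9-yl)butanoate | CC(C)(C)OC(=O)CCCB1C2CCCC1CCC2
F9 | step 4 | tert-butyl (Z)-7-hydroxy-5-methylhept-5-enoate | CC(C)(C)OC(=O)CCC/C(C)=C\CO
F10 | step 4 | tert-butyl (5S,6S)-6-bromo-5-chloro-7-hydroxy-5-methylheptanoate | CC(C)(C)OC(=O)CCC[C@](C)(Cl)[C@@H](Br)CO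
F11 | step 4 | tert-butyl (5S,6S)-6-bromo-7-[tert-butyl(diphenyl)silyl]oxy-5-chloro-5-methylheptanoate | CC(C)(C)OC(=O)CCC[C@](C)(Cl)[C@@H](Br)CO[Si](c1ccccc1)(c1ccccc1)C(C)(C)C
F12 | step 4 | (5S,6S)-6-bromo-7-[tert-butyl(diphenyl)silyl]oxy-5-chloro-5-methylheptanoic acid | OC(=O)CCC[C@](C)(Cl)[C@@H](Br)CO[Si](c1ccccc1)(c1ccccc1)C(C)(C)C
F13 | step 4 | mixed pivalic anhydride of F12 | CC(C)(C)C(=O)OC(=O)CCC[C@](C)(Cl)[C@@H](Br)CO[Si](c1ccccc1)(c1ccccc1)C(C)(C)C
F14 | step 4 | (R)-4-benzyl-3-{(5S,6S)-6-bromo-7-[tert-butyl(diphenyl)silyl]oxy-5-chloro-5-methylheptanoyl}oxazolidin-2-one | O=C(CCC[C@](C)(Cl)[C@@H](Br)CO[Si](c1ccccc1)(c1ccccc1)C(C)(C)C)N1[C@H](Cc2ccccc2)COC1=O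
F0 | step 12 | none | none
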